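**Retrosynthetic overview**
- Convention: ring A is the methoxy ring on carbonyl carbon C7, ring B the ring on carbonyl carbon C8, and C1 of each ring bears its carbonyl.
- The prenyl group at C3 of ring B comes last, by aromatic Claisen rearrangement of the ring-B O4 1,1-dimethylallyl ether, itself made from the O4 phenol by propargylation and semihydrogenation.
- The two aryl C2–O bonds are disconnected together, by twofold carbonyl-directed C–H oxygenation of 4-methoxy-4'-pivaloyloxybenzil. The strategy rests on each ring carrying its hydroxyl at C2, next to the C1 that bears its own carbonyl (C7=O for ring A, C8=O for ring B), which is where a ketone oxygen delivers a metal.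
- The benzil comes from Riley oxidation of the deoxybenzoin pivalate; the C8–C1(ring B) bond comes from para Friedel–Crafts acylation of phenol with 4-methoxyphenylacetic acid.
- No ring is formed: both benzene rings are bought and only decorated, ring B before ring A only in the sense that the acylation builds on phenol.

Key step: step 4

Remark: every 2-hydroxybenzil of the route is written as the open-chain dione; its ring-chain tautomer (a 2-aryl-2-hydroxybenzofuran-3(2H)-one) is assumed to equilibrate freely and not to divert any step.

**Step 1**
Reactants: 1 phenol; 2 4-methoxyphenylacetic acid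
Product: 3 1-(4-hydroxyphenyl)-2-(4-methoxyphenyl)ethanone
Conditions: BF3·OEt2 (solvent), phenol in excess, 85 °C; aq. NaOAc work-up
Reagents that add atoms: none
Why: Friedel–Crafts acylation (BF3-mediated, possibly through the phenyl ester and a Fries shift) should go to the unhindered para position of the strongly activated phenol, while the anisole ring of the acid, with its para position blocked, is the poorer nucleophile, so self-acylation should stay minor.

**Step 2**
Reactants: 3 1-(4-hydroxyphenyl)-2-(4-methoxyphenyl)ethanone; 4 pivaloyl chloride
Product: 5 4-[2-(4-methoxyphenyl)acetyl]phenyl pivalate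
Conditions: Et3N, DMAP (cat.), CH2Cl2, 0 °C to rt
Reagents that add atoms: none
Why: DMAP-catalysed O-acylation (esterification) of the phenol is far faster than enol acylation of the ketone, and the pivalate masks the phenol and keeps ring B electron-poor towards the oxidants of steps 3 and 4.

**Step 3**
Reactants: 5 4-[2-(4-methoxyphenyl)acetyl]phenyl pivalate
Product: 6 1-(4-methoxyphenyl)-2-[4-(pivaloyloxy)phenyl]ethane-1,2-dione
Conditions: SeO2, dioxane/H2O, 100 °C
Reagents that add atoms: selenium dioxide, O=[Se]=O
Why: Riley oxidation, in which SeO2 attacks the enol of the doubly activated methylene and the selenium ester collapses to the 1,2-diketone, should leave the aryl pivalate and the methyl ether untouched.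

**Step 4**
Reactants: 6 1-(4-methoxyphenyl)-2-[4-(pivaloyloxy)phenyl]ethane-1,2-dione
Product: 8 1-(2-hydroxy-4-methoxyphenyl)-2-[2-hydroxy-4-(pivaloyloxy)phenyl]ethane-1,2-dione, via bis(trifluoroacetate) ester 7 (not isolated)
Conditions: [RuCl2(p-cymene)]2 (5 mol %), PhI(OCOCF3)2 (2.5 equiv), CF3CO2H/(CF3CO)2O, 60 °C; then H2O/THF, rt
Reagents that add atoms: [bis(trifluoroacetoxy)iodo]benzene, O=C(OI(OC(=O)C(F)(F)F)c1ccccc1)C(F)(F)F
Why: Proposed new method: each carbonyl oxygen (C7=O for ring A, C8=O for ring B) should bind a cationic divalent ruthenium trifluoroacetate, concerted metalation–deprotonation at an ortho C–H bond of its own ring should give a five-membered ruthenacycle, the trivalent iodine reagent should oxidise it to a tetravalent ruthenium aryl trifluoroacetate, and C–O reductive elimination should release the aryl trifluoroacetate and divalent ruthenium, the cycle then running again on the other ring before water cleaves both trifluoroacetates. The closest known reaction type is the [RuCl2(p-cymene)]2- or Pd(OAc)2-catalysed ketone-directed ortho C–H hydroxylation of simple aryl ketones with PhI(OCOCF3)2 in CF3CO2H/(CF3CO)2O; new here is a 1,2-dione acting as a twofold directing group. No ring is closed and no stereocentre is formed. Within each ring no site question arises because both rings are para-substituted and their two ortho positions are equivalent, and C3 and C5 should stay untouched because the ketone is a far better donor than the pivalate carbonyl or the ether oxygen. One oxygenation per ring is secured because the first trifluoroacetoxy group deactivates its ring and twists the aroyl group out of plane, which weakens that carbonyl as a director for the second ortho position. The aroyl and pivaloyloxy groups should keep both rings electron-poor enough to resist single-electron oxidation by the iodine reagent, which is why the free phenol and the prenyl group are introduced only afterwards.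

**Step 5**
Reactants: 8 1-(2-hydroxy-4-methoxyphenyl)-2-[2-hydroxy-4-(pivaloyloxy)phenyl]ethane-1,2-dione
Product: 9 1-(2,4-dihydroxyphenyl)-2-(2-hydroxy-4-methoxyphenyl)ethane-1,2-dione
Conditions: K2CO3, MeOH, rt; mildly acidic work-up
Reagents that add atoms: none
Why: Base-mediated transesterification (methanolysis) of the aryl pivalate, activated by its para acyl group, should be fast at room temperature, while the dione, present as an electron-rich phenoxide, should be protected from benzilic ester rearrangement.

**Step 6**
Reactants: 9 1-(2,4-dihydroxyphenyl)-2-(2-hydroxy-4-methoxyphenyl)ethane-1,2-dione; 10 3-chloro-3-methylbut-1-yne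
Product: 11 1-[2-hydroxy-4-(2-methylbut-3-yn-2-yloxy)phenyl]-2-(2-hydroxy-4-methoxyphenyl)ethane-1,2-dione
Conditions: DBU (1.1 equiv), CuCl2 (1 mol %), MeCN, 0 °C
Reagents that add atoms: none
Why: Copper-catalysed propargylic O-alkylation of the tertiary propargylic chloride should take place at O4 of ring B, the most acidic and only non-chelated phenol, because both C2 hydroxyls are held in hydrogen bonds to their neighbouring carbonyls.

**Step 7**
Reactants: 11 1-[2-hydroxy-4-(2-methylbut-3-yn-2-yloxy)phenyl]-2-(2-hydroxy-4-methoxyphenyl)ethane-1,2-dione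
Product: 12 1-[2-hydroxy-4-(2-methylbut-3-en-2-yloxy)phenyl]-2-(2-hydroxy-4-methoxyphenyl)ethane-1,2-dione
Conditions: H2 (1 atm, one equivalent taken up), Pd/CaCO3 poisoned with Pb(OAc)2 (Lindlar catalyst), quinoline, EtOAc, rt
Reagents that add atoms: none
Why: Lindlar semihydrogenation should stop at the alkene because the terminal alkyne binds the poisoned palladium surface much more strongly than the resulting vinyl group or the aryl dione.

**Step 8**
Reactants: 12 1-[2-hydroxy-4-(2-methylbut-3-en-2-yloxy)phenyl]-2-(2-hydroxy-4-methoxyphenyl)ethane-1,2-dione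
Product: 14 licoagrodione [1-(2,4-dihydroxy-3-prenylphenyl)-2-(2-hydroxy-4-methoxyphenyl)ethane-1,2-dione], via ortho-dienone 13 (not isolated)
Conditions: PhNEt2, 150 °C, argon
Reagents that add atoms: none
Why: Aromatic Claisen rearrangement, a [3,3] shift that turns the tertiary allyl ether into a linear prenyl group, should go to C3 and not C5 because the C2–OH···O=C8 hydrogen bond fixes more double-bond character in the C3–C4 bond, and enolisation of the dienone then restores ring B.

**Compound list**
1 | phenol | Oc1ccccc1 | starting material
2 | 4-methoxyphenylacetic acid | COc1ccc(CC(=O)O)cc1 | starting material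
3 | 1-(4-hydroxyphenyl)-2-(4-methoxyphenyl)ethanone | COc1ccc(CC(=O)c2ccc(O)cc2)cc1 | intermediate
4 | pivaloyl chloride | CC(C)(C)C(=O)Cl | starting material
5 | 4-[2-(4-methoxyphenyl)acetyl]phenyl pivalate | COc1ccc(CC(=O)c2ccc(OC(=O)C(C)(C)C)cc2)cc1 | intermediate
6 | 1-(4-methoxyphenyl)-2-[4-(pivaloyloxy)phenyl]ethane-1,2-dione | COc1ccc(C(=O)C(=O)c2ccc(OC(=O)C(C)(C)C)cc2)cc1 | intermediate
7 | 1-[4-methoxy-2-(trifluoroacetoxy)phenyl]-2-[4-(pivaloyloxy)-2-(trifluoroacetoxy)phenyl]ethane-1,2-dione | COc1ccc(C(=O)C(=O)c2ccc(OC(=O)C(C)(C)C)cc2OC(=O)C(F)(F)F)c(OC(=O)C(F)(F)F)c1 | intermediate (not isolated)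
8 | 1-(2-hydroxy-4-methoxyphenyl)-2-[2-hydroxy-4-(pivaloyloxy)phenyl]ethane-1,2-dione | COc1ccc(C(=O)C(=O)c2ccc(OC(=O)C(C)(C)C)cc2O)c(O)c1 | intermediate
9 | 1-(2,4-dihydroxyphenyl)-2-(2-hydroxy-4-methoxyphenyl)ethane-1,2-dione | COc1ccc(C(=O)C(=O)c2ccc(O)cc2O)c(O)c1 | intermediate
10 | 3-chloro-3-methylbut-1-yne | C#CC(C)(C)Cl | starting material
11 | 1-[2-hydroxy-4-(2-methylbut-3-yn-2-yloxy)phenyl]-2-(2-hydroxy-4-methoxyphenyl)ethane-1,2-dione | COc1ccc(C(=O)C(=O)c2ccc(OC(C)(C)C#C)cc2O)c(O)c1 | intermediate
12 | 1-[2-hydroxy-4-(2-methylbut-3-en-2-yloxy)phenyl]-2-(2-hydroxy-4-methoxyphenyl)ethane-1,2-dione | COc1ccc(C(=O)C(=O)c2ccc(OC(C)(C)C=C)cc2O)c(O)c1 | intermediate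
13 | 3-hydroxy-4-[(2-hydroxy-4-methoxyphenyl)(oxo)acetyl]-2-(3-methylbut-2-en-1-yl)cyclohexa-3,5-dien-1-one (racemic at C2) | COc1ccc(C(=O)C(=O)C2=C(O)C(CC=C(C)C)C(=O)C=C2)c(O)c1 | intermediate (not isolated)
14 | licoagrodione, 1-[2,4-dihydroxy-3-(3-methylbut-2-en-1-yl)phenyl]-2-(2-hydroxy-4-methoxyphenyl)ethane-1,2-dione | COc1ccc(C(=O)C(=O)c2ccc(O)c(CC=C(C)C)c2O)c(O)c1 | target

**Total step count:** 8
**Longest linear sequence:** 8 steps (phenol 1 to licoagrodione 14)

**Steps most likely to fail**

1. Step 4 (carries the label "Proposed new method:").
   - What may go wrong: the two adjacent carbonyls may bind the metal together as an O,O-chelate so that C–H cleavage stalls; the iodine reagent may oxidise the anisole ring by single-electron transfer or cleave the dione C–C bond; or oxygenation may stop after the first ring.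
   - Fallback (known chemistry only): give up C–H oxygenation and bring both ortho oxygens in with the building blocks. No numbered intermediate before 8 carries these oxygens, so the fallback sets out at the start of the route, in the place of compounds 1 and 2, and comes back at compound 9.
   - Resorcinol (Oc1cccc(O)c1) should be acylated at C4 with 2,4-dimethoxyphenylacetic acid (COc1ccc(CC(=O)O)c(OC)c1) in BF3·OEt2 at 85 °C, the standard deoxybenzoin synthesis, to give 1-(2,4-dihydroxyphenyl)-2-(2,4-dimethoxyphenyl)ethanone F1.
   - Riley oxidation with SeO2 in aqueous dioxane should then give 1-(2,4-dihydroxyphenyl)-2-(2,4-dimethoxyphenyl)ethane-1,2-dione F2.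
   - BCl3 in CH2Cl2 at −78 to 0 °C should remove only the methyl group ortho to the C7 carbonyl, through the six-membered boron chelate, and leave the para methoxy group in place, which gives 9.

2. Step 8.
   - What may go wrong: at the temperature of the rearrangement the tertiary allyl ether may ionise and lose isoprene (return to 9), part of the migration may go to C5, or the new prenyl group may cyclise onto a neighbouring hydroxyl.
   - Fallback: it sets out from compound 9 and comes back at compound 14, bypassing 11 and 12.
   - O4-allylation with allyl bromide (C=CCBr), K2CO3, DMF, rt should give 1-[4-(allyloxy)-2-hydroxyphenyl]-2-(2-hydroxy-4-methoxyphenyl)ethane-1,2-dione F3; a primary allyl ether cannot fragment to a diene.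
   - Claisen rearrangement in PhNEt2 at 200 °C, well known to go to C3 in 4-allyloxy-2-hydroxyaryl ketones, should give 1-(3-allyl-2,4-dihydroxyphenyl)-2-(2-hydroxy-4-methoxyphenyl)ethane-1,2-dione F4.
   - Olefin cross-metathesis with excess 2-methylbut-2-ene and second-generation Grubbs catalyst, (H2IMes)(PCy3)Cl2Ru=CHPh, in CH2Cl2 at 40 °C should convert the allyl group into the prenyl group and give 14.

3. Step 7.
   - What may go wrong: hydrogen uptake may run on to the saturated tert-pentyl ether, or the 1,2-dione may be reduced to the benzoin on the palladium surface.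
   - Fallback: it sets out from compound 9 and comes back at compound 12, and replaces steps 6 and 7 without any hydrogenation.
   - Decarboxylative Tsuji–Trost O-allylation of 9 with tert-butyl 2-methylbut-3-en-2-yl carbonate (C=CC(C)(C)OC(=O)OC(C)(C)C) and Pd(PPh3)4 (zerovalent palladium) in THF at 0 °C should give 12 directly; under kinetic control the phenoxide of O4 attacks the more substituted terminus of the allyl palladium intermediate.

**Further compounds**
F1 | step 4 | 1-(2,4-dihydroxyphenyl)-2-(2,4-dimethoxyphenyl)ethanone | COc1ccc(CC(=O)c2ccc(O)cc2O)c(OC)c1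
F2 | step 4 | 1-(2,4-dihydroxyphenyl)-2-(2,4-dimethoxyphenyl)ethane-1,2-dione | COc1ccc(C(=O)C(=O)c2ccc(O)cc2O)c(OC)c1
F3 | step 8 | 1-[4-(allyloxy)-2-hydroxyphenyl]-2-(2-hydroxy-4-methoxyphenyl)ethane-1,2-dione | COc1ccc(C(=O)C(=O)c2ccc(OCC=C)cc2O)c(O)c1
F4 | step 8 | 1-(3-allyl-2,4-dihydroxyphenyl)-2-(2-hydroxy-4-methoxyphenyl)ethane-1,2-dione | COc1ccc(C(=O)C(=O)c2ccc(O)c(CC=C)c2O)c(O)c1
F0 | step 7 | none | none
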